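**Plan**

1. Cuts: the Wittig bonds C11=C12 and C11'=C12' divide the C40 polyene into a ring A C15 phosphonium salt, the commercial C10 trienedial and a furanoid C15 phosphonium salt. The ring A half is then cut at C8–C9 (alkenyl addition, then dehydration to E-C7=C8) and at C1–C6. The ring B half is cut at O–C8' and C8'–C9'.
2. Enabling feature: in ring A the gem-dimethyl carbon C1 and the two carbinol carbons C6 and C5 sit side by side, and none bears hydrogen. An early-transition-state attack of a tertiary C1 radical on C6 can join such centres. A five-membered carbonate bridging O5 and O6 leaves cis fusion as the only geometry open to the new six-membered ring.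
3. Forward, ring A half: geraniol supplies C1–C7 and methyl chloroformate supplies C8. CO2 closes the temporary carbonate ring, the radical step then closes ring A, and one enol triflate brings C9–C11.
4. Forward, ring B half: the carbocycle comes from β-cyclocitral. Epoxide, alkynyl epoxide, enyne and hydroxy-allene follow, and the dihydrofuran closes last. The chain is joined in the order ring B salt plus C10 dialdehyde, then ring A salt.
5. Stereochemistry: C5 and C5' come from two Sharpless epoxidations with D-(−)-diethyl tartrate. C6 follows from C5 through the carbonate tether. C8' follows from C5' through a syn SN2' hydride delivery (allene axis) and axis-to-centre transfer.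

Key step: step 6

Remark: carotenoid numbering is used for all intermediates. The hindered Z isomers that the two Wittig steps form at C11=C12 and C11'=C12' are assumed to equilibrate to E on warming.

**Step 1**
Reactants: 1 geraniol
Product: 2 (2R,3R)-2,3-epoxygeraniol
Conditions: Ti(OiPr)4 (5 mol %), D-(−)-diethyl tartrate (6 mol %), t-BuOOH, 4 Å MS, CH2Cl2, −20 °C
Reagents that add atoms: tert-butyl hydroperoxide CC(C)(C)OO
Why: The Katsuki–Sharpless asymmetric epoxidation touches only the allylic alkene, and the D-(−)-tartrate complex delivers oxygen to the face that makes the quaternary carbon (the later C5) R.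

**Step 2**
Reactants: 2 (2R,3R)-2,3-epoxygeraniol
Product: 3 (2R,3S)-3-(chloromethyl)-2-methyl-2-(4-methylpent-3-en-1-yl)oxirane
Conditions: PPh3, CCl4, NaHCO3, reflux
Reagents that add atoms: carbon tetrachloride ClC(Cl)(Cl)Cl
Why: The Appel chlorination exchanges the primary hydroxyl under nearly neutral conditions that leave the oxirane and the distal alkene alone.

**Step 3**
Reactants: 3 (2R,3S)-3-(chloromethyl)-2-methyl-2-(4-methylpent-3-en-1-yl)oxirane
Product: 4 (3R)-3,7-dimethyloct-6-en-1-yn-3-ol
Conditions: n-BuLi (3.2 equiv), THF, −78 to −30 °C; then H2O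
Reagents that add atoms: none
Why: Base-induced double elimination of a 2,3-epoxy chloride opens the oxirane at the CH–O bond and then loses HCl, so the C–O bond at the quaternary carbon C5 and its configuration are never touched.

**Step 4**
Reactants: 4 (3R)-3,7-dimethyloct-6-en-1-yn-3-ol; 5 methyl chloroformate
Product: 6 methyl (4R)-4-hydroxy-4,8-dimethylnon-7-en-2-ynoate
Conditions: n-BuLi (2.05 equiv), THF, −78 °C; 5 (1.0 equiv), −78 °C; then AcOH
Reagents that add atoms: none
Why: In this C-acylation of the alkoxide/acetylide dianion the acetylide carbon should react with the chloroformate at −78 °C much faster than the hindered tertiary lithium alkoxide.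

**Step 5**
Reactants: 6 methyl (4R)-4-hydroxy-4,8-dimethylnon-7-en-2-ynoate; 7 carbon dioxide
Product: 8 methyl (2Z)-2-[(5R)-5-methyl-5-(4-methylpent-3-en-1-yl)-2-oxo-1,3-dioxolan-4-ylidene]acetate
Conditions: AgOAc (10 mol %), DBU (1.0 equiv), CO2 (1 MPa), toluene, 25 °C, dark
Reagents that add atoms: none
Why: In this silver-catalysed carboxylative cyclisation of a tertiary propargylic alcohol the carbonate anion adds 5-exo-dig and anti to silver at C6, which is also the Michael position of the alkynoate, so the Z-alkylidene carbonate forms and C5 is untouched.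

**Step 6**
Reactants: 8 methyl (2Z)-2-[(5R)-5-methyl-5-(4-methylpent-3-en-1-yl)-2-oxo-1,3-dioxolan-4-ylidene]acetate
Product: 9 methyl 2-[(3aS,7aR)-4,4,7a-trimethyl-2-oxohexahydro-1,3-benzodioxol-3a-yl]acetate
Conditions: Fe(acac)3 (0.3 equiv), PhSiH3 (2.5 equiv, added over 2 h), i-PrOH (0.02 M), 40 °C, Ar
Reagents that add atoms: none
Why: Proposed new method: an iron hydride made from Fe(acac)3 and the silane hands a hydrogen atom to C2 of the trisubstituted alkene, the resulting nucleophilic tertiary C1 radical adds to C6 (the oxygen-bearing beta carbon of the enol-carbonate acrylate), and the ester-stabilised C7 radical is reduced by divalent iron and protonated by the alcohol. The closest known reaction types are the iron-catalysed hydrogen-atom-transfer reductive (Giese-type) cyclisation of alkenes onto acceptor alkenes, which builds vicinal quaternary carbons, and radical cyclisation onto beta-alkoxyacrylates, while an alkylidene cyclic carbonate as acceptor has not been shown. Ring A closes in the 6-exo-trig mode, with C1 bonding to C6 and C7 left exocyclic. The new stereocentre C6 is dictated by C5, because the chain reaches C6 only from the face of the dioxolanone on which C4 stands and a cyclohexane can be fused to the five-membered carbonate only cis, which places C7 cis to the C5 methyl group and both oxygens on the other face. The step needs chemoselective hydrogen-atom transfer to the electron-rich prenyl alkene rather than the electron-poor, fully beta-substituted acceptor, and attack at C6 rather than C7, and both follow from polarity matching reinforced by the exo preference. Expulsion of carbonate from a C7 enolate is countered by the protic but poorly nucleophilic i-PrOH, which should protonate C7 quickly and open the activated carbonate only slowly.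

**Step 7**
Reactants: 9 methyl 2-[(3aS,7aR)-4,4,7a-trimethyl-2-oxohexahydro-1,3-benzodioxol-3a-yl]acetate
Product: 10 2-[(3aS,7aR)-4,4,7a-trimethyl-2-oxohexahydro-1,3-benzodioxol-3a-yl]acetaldehyde
Conditions: i-Bu2AlH (1.1 equiv), toluene, −78 °C; MeOH, then aq potassium sodium tartrate; used crude
Reagents that add atoms: none
Why: The partial ester reduction stops at the aluminium hemiacetal at −78 °C, and the less electrophilic carbonate, flanked by two quaternary carbons, should be spared by one equivalent of hydride.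

**Step 8**
Reactants: 11 ethyl acetoacetate
Product: 12 ethyl (2E)-3-(trifluoromethylsulfonyloxy)but-2-enoate
Conditions: Tf2O, aq Me4NOH, hexanes, 5 °C
Reagents that add atoms: triflic anhydride O=S(=O)(OS(=O)(=O)C(F)(F)F)C(F)(F)F
Why: In this O-triflation of the acetoacetate enolate under Schotten–Baumann conditions the non-chelating tetramethylammonium ion favours the E-enolate and hence the E-enol triflate.

**Step 9**
Reactants: 10 2-[(3aS,7aR)-4,4,7a-trimethyl-2-oxohexahydro-1,3-benzodioxol-3a-yl]acetaldehyde; 12 ethyl (2E)-3-(trifluoromethylsulfonyloxy)but-2-enoate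
Product: 13 ethyl (2E)-4-hydroxy-3-methyl-5-[(3aS,7aR)-4,4,7a-trimethyl-2-oxohexahydro-1,3-benzodioxol-3a-yl]pent-2-enoate (both C8 epimers)
Conditions: CrCl2 (4 equiv), NiCl2 (2 mol %), DMF, 25 °C
Reagents that add atoms: none
Why: The Nozaki–Hiyama–Kishi coupling is non-basic and aldehyde-selective, so the beta-carbonate aldehyde is not enolised, ester and carbonate survive, the alkenyl geometry is kept, and both C8 epimers are usable because C8 becomes sp2 in the next step.

**Step 10**
Reactants: 13 ethyl (2E)-4-hydroxy-3-methyl-5-[(3aS,7aR)-4,4,7a-trimethyl-2-oxohexahydro-1,3-benzodioxol-3a-yl]pent-2-enoate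
Product: 14 ethyl (2E,4E)-3-methyl-5-[(3aS,7aR)-4,4,7a-trimethyl-2-oxohexahydro-1,3-benzodioxol-3a-yl]penta-2,4-dienoate
Conditions: Burgess reagent (MeO2CN(−)SO2N(+)Et3, 2 equiv), toluene, 60 °C
Reagents that add atoms: none
Why: The Burgess dehydration is a neutral thermal syn elimination for which only the C7 hydrogens are available, and the transition state that keeps the bulky ring and C9 apart should give E-C7=C8 in conjugation with the enoate.

**Step 11**
Reactants: 14 ethyl (2E,4E)-3-methyl-5-[(3aS,7aR)-4,4,7a-trimethyl-2-oxohexahydro-1,3-benzodioxol-3a-yl]penta-2,4-dienoate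
Product: 15 (1S,2R)-1-[(1E,3E)-5-hydroxy-3-methylpenta-1,3-dien-1-yl]-2,6,6-trimethylcyclohexane-1,2-diol
Conditions: LiAlH4 (3 equiv), Et2O, −20 to 0 °C; Na2SO4·10H2O
Reagents that add atoms: none
Why: The hydride reduction takes the dienoate to the allylic alcohol and the cyclic carbonate to the free cis-diol in one operation by attack at the carbonyl carbons only, with no acid present that could ionise the allylic C6–O bond.

**Step 12**
Reactants: 15 (1S,2R)-1-[(1E,3E)-5-hydroxy-3-methylpenta-1,3-dien-1-yl]-2,6,6-trimethylcyclohexane-1,2-diol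
Product: 17 {(2E,4E)-5-[(1S,2R)-1,2-dihydroxy-2,6,6-trimethylcyclohexyl]-3-methylpenta-2,4-dien-1-yl}triphenylphosphonium bromide, via ring A dienyl bromide 16 (not isolated)
Conditions: CBr4 (1.1 equiv), PPh3 (1.15 equiv), 2,6-lutidine (0.3 equiv), CH2Cl2, −20 °C; then PPh3 (1.2 equiv), 25 °C
Reagents that add atoms: carbon tetrabromide BrC(Br)(Br)Br; triphenylphosphine c1ccc(cc1)P(c1ccccc1)c1ccccc1
Why: The Appel bromination picks the primary allylic hydroxyl over the two hindered tertiary ones in a buffered neutral medium, and SN2 quaternisation of PPh3 then gives the Wittig salt without the acid of the PPh3·HBr method.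

**Step 13**
Reactants: 18 β-cyclocitral
Product: 19 β-cyclogeraniol
Conditions: NaBH4, MeOH, 0 °C
Reagents that add atoms: none
Why: Borohydride reduces the hindered enal in the 1,2 sense to the allylic alcohol that the directed epoxidation needs.

**Step 14**
Reactants: 19 β-cyclogeraniol
Product: 20 [(1R,6R)-2,2,6-trimethyl-7-oxabicyclo[4.1.0]heptan-1-yl]methanol
Conditions: Ti(OiPr)4 (20 mol %), D-(−)-diethyl tartrate (25 mol %), t-BuOOH, 4 Å MS, CH2Cl2, −20 °C
Reagents that add atoms: tert-butyl hydroperoxide CC(C)(C)OO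
Why: The Katsuki–Sharpless epoxidation of this tetrasubstituted allylic alcohol with the D-(−)-tartrate complex places oxygen on the face that makes C5' R (and C6' R in this alcohol).

**Step 15**
Reactants: 20 [(1R,6R)-2,2,6-trimethyl-7-oxabicyclo[4.1.0]heptan-1-yl]methanol
Product: 21 (1S,6R)-2,2,6-trimethyl-7-oxabicyclo[4.1.0]heptane-1-carbaldehyde
Conditions: n-Pr4N[RuO4] (5 mol %), N-methylmorpholine N-oxide, 4 Å MS, CH2Cl2, 25 °C
Reagents that add atoms: none
Why: The Ley–Griffith oxidation is neutral and leaves the acid-sensitive tetrasubstituted epoxide intact, and only the descriptor at C6' changes, not the geometry.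

**Step 16**
Reactants: 21 (1S,6R)-2,2,6-trimethyl-7-oxabicyclo[4.1.0]heptane-1-carbaldehyde; 22 dimethyl (1-diazo-2-oxopropyl)phosphonate
Product: 23 (1R,6R)-1-ethynyl-2,2,6-trimethyl-7-oxabicyclo[4.1.0]heptane
Conditions: K2CO3 (2 equiv), MeOH, 0 to 25 °C
Reagents that add atoms: none
Why: The Ohira–Bestmann homologation works under mild carbonate base on an aldehyde that has no alpha hydrogen, so nothing can epimerise and the epoxide survives.

**Step 17**
Reactants: 23 (1R,6R)-1-ethynyl-2,2,6-trimethyl-7-oxabicyclo[4.1.0]heptane; 12 ethyl (2E)-3-(trifluoromethylsulfonyloxy)but-2-enoate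
Product: 24 ethyl (2E)-3-methyl-5-[(1R,6R)-2,2,6-trimethyl-7-oxabicyclo[4.1.0]heptan-1-yl]pent-2-en-4-ynoate
Conditions: PdCl2(PPh3)2 (3 mol %), CuI (6 mol %), Et3N, THF, 25 °C
Reagents that add atoms: none
Why: In this Sonogashira coupling zerovalent palladium inserts into the electron-poor enol triflate with retention of the E geometry far faster than it can ionise the hindered alkynyl epoxide.

**Step 18**
Reactants: 24 ethyl (2E)-3-methyl-5-[(1R,6R)-2,2,6-trimethyl-7-oxabicyclo[4.1.0]heptan-1-yl]pent-2-en-4-ynoate
Product: 25 (2E)-5-[(2R)-2-hydroxy-2,6,6-trimethylcyclohexylidene]-3-methylpenta-2,4-dien-1-ol (allene axis R, C9' on the ring face opposite to the 5'-OH)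
Conditions: i-Bu2AlH (5 equiv), CH2Cl2, −78 to 0 °C; aq potassium sodium tartrate
Reagents that add atoms: none
Why: After reducing the ester, the aluminium hydride bound to the oxirane oxygen delivers hydride to C8' on the face of the departing C6'–O bond (syn SN2' opening of an alkynyl epoxide, the established entry to allenic carotenoid end groups), which keeps C5' and sets the R allene axis.

**Step 19**
Reactants: 25 (2E)-5-[(2R)-2-hydroxy-2,6,6-trimethylcyclohexylidene]-3-methylpenta-2,4-dien-1-ol
Product: 26 (2E)-3-[(2S,7aR)-4,4,7a-trimethyl-2,4,5,6,7,7a-hexahydro-1-benzofuran-2-yl]but-2-en-1-ol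
Conditions: AgNO3 (20 mol %), CaCO3, acetone–H2O, 25 °C, dark
Reagents that add atoms: none
Why: The silver-catalysed 5-endo cycloisomerisation of an alpha-hydroxyallene to a 2,5-dihydrofuran runs by anti oxymetalation of C7'=C8' and protodemetalation with axis-to-centre chirality transfer, so C9' stays on the face of the 5'-methyl group and C8' becomes S.

**Step 20**
Reactants: 26 (2E)-3-[(2S,7aR)-4,4,7a-trimethyl-2,4,5,6,7,7a-hexahydro-1-benzofuran-2-yl]but-2-en-1-ol
Product: 28 {(2E)-3-[(2S,7aR)-4,4,7a-trimethyl-2,4,5,6,7,7a-hexahydro-1-benzofuran-2-yl]but-2-en-1-yl}triphenylphosphonium bromide, via furanoid allylic bromide 27 (not isolated)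
Conditions: CBr4 (1.1 equiv), PPh3 (1.15 equiv), 2,6-lutidine (0.3 equiv), CH2Cl2, −20 °C; then PPh3 (1.2 equiv), 25 °C
Reagents that add atoms: carbon tetrabromide BrC(Br)(Br)Br; triphenylphosphine c1ccc(cc1)P(c1ccccc1)c1ccccc1
Why: Appel bromination and SN2 quaternisation of PPh3 avoid every proton source that could ionise the doubly allylic C8'–O bond and epimerise C8'.

**Step 21**
Reactants: 28 furanoid C15 phosphonium bromide; 29 (2E,4E,6E)-2,7-dimethylocta-2,4,6-trienedial
Product: 30 all-E C25 furanoid apocarotenal (C12 aldehyde, 5'R,8'S)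
Conditions: 29 (2 equiv), NaOMe (1.05 equiv, added slowly to the mixture), CH2Cl2–MeOH, 0 °C; then EtOH, 60 °C
Reagents that add atoms: none
Why: In this Wittig olefination the excess dialdehyde secures mono-condensation, and releasing the ylide in the presence of the aldehyde lets it be trapped before the poor alkoxide leaving group at C8' can be lost.

**Step 22**
Reactants: 17 ring A C15 phosphonium bromide; 30 all-E C25 furanoid apocarotenal
Product: 31 (5R,6S,5'R,8'S)-5',8'-epoxy-5,6,5',8'-tetrahydro-β,β-carotene-5,6-diol (target CNP0378030.2)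
Conditions: 1,2-epoxybutane (10 equiv), EtOH, 70 °C, Ar, dark
Reagents that add atoms: none
Why: In this Wittig olefination epoxybutane scavenges HBr and frees the ylide slowly beside the aldehyde, so the free C6 hydroxyl (a poor leaving group) is not expelled, no stereocentre is touched, and the heating equilibrates the hindered 11Z bond to all-E.

**Compound list**

| No. | Name | SMILES | Role |
|---|---|---|---|
1 | geraniol | CC(C)=CCC/C(C)=C/CO | starting material
2 | (2R,3R)-2,3-epoxygeraniol | OC[C@H]1O[C@]1(C)CCC=C(C)C | intermediate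
3 | (2R,3S)-3-(chloromethyl)-2-methyl-2-(4-methylpent-3-en-1-yl)oxirane | ClC[C@H]1O[C@]1(C)CCC=C(C)C | intermediate
4 | (3R)-3,7-dimethyloct-6-en-1-yn-3-ol | C#C[C@](C)(O)CCC=C(C)C | intermediate
5 | methyl chloroformate | COC(=O)Cl | starting material
6 | methyl (4R)-4-hydroxy-4,8-dimethylnon-7-en-2-ynoate | COC(=O)C#C[C@](C)(O)CCC=C(C)C | intermediate
7 | carbon dioxide | O=C=O | starting material
8 | methyl (2Z)-2-[(5R)-5-methyl-5-(4-methylpent-3-en-1-yl)-2-oxo-1,3-dioxolan-4-ylidene]acetate | COC(=O)/C=C1\OC(=O)O[C@]1(C)CCC=C(C)C | intermediate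
9 | methyl 2-[(3aS,7aR)-4,4,7a-trimethyl-2-oxohexahydro-1,3-benzodioxol-3a-yl]acetate | COC(=O)C[C@]1(OC(=O)O2)C(C)(C)CCC[C@]12C | intermediate
10 | 2-[(3aS,7aR)-4,4,7a-trimethyl-2-oxohexahydro-1,3-benzodioxol-3a-yl]acetaldehyde | O=CC[C@]1(OC(=O)O2)C(C)(C)CCC[C@]12C | intermediate
11 | ethyl acetoacetate | CCOC(=O)CC(C)=O | starting material
12 | ethyl (2E)-3-(trifluoromethylsulfonyloxy)but-2-enoate | CCOC(=O)/C=C(C)/OS(=O)(=O)C(F)(F)F | intermediate
13 | ethyl (2E)-4-hydroxy-3-methyl-5-[(3aS,7aR)-carbonate ring A]pent-2-enoate, C8 epimers | CCOC(=O)/C=C(C)/C(O)C[C@]1(OC(=O)O2)C(C)(C)CCC[C@]12C | intermediate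
14 | ethyl (2E,4E)-3-methyl-5-[(3aS,7aR)-carbonate ring A]penta-2,4-dienoate | CCOC(=O)/C=C(C)/C=C/[C@]1(OC(=O)O2)C(C)(C)CCC[C@]12C | intermediate
15 | (1S,2R)-1-[(1E,3E)-5-hydroxy-3-methylpenta-1,3-dien-1-yl]-2,6,6-trimethylcyclohexane-1,2-diol | OC/C=C(C)/C=C/[C@]1(O)C(C)(C)CCC[C@@]1(C)O | intermediate
16 | (1S,2R)-1-[(1E,3E)-5-bromo-3-methylpenta-1,3-dien-1-yl]-2,6,6-trimethylcyclohexane-1,2-diol | BrC/C=C(C)/C=C/[C@]1(O)C(C)(C)CCC[C@@]1(C)O | intermediate (not isolated)
17 | ring A C15 triphenylphosphonium bromide | [Br-].c1ccccc1[P+](c1ccccc1)(c1ccccc1)C/C=C(C)/C=C/[C@]1(O)C(C)(C)CCC[C@@]1(C)O | intermediate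
18 | β-cyclocitral | CC1=C(C=O)C(C)(C)CCC1 | starting material
19 | β-cyclogeraniol | CC1=C(CO)C(C)(C)CCC1 | intermediate
20 | [(1R,6R)-2,2,6-trimethyl-7-oxabicyclo[4.1.0]heptan-1-yl]methanol | OC[C@@]12O[C@]1(C)CCCC2(C)C | intermediate
21 | (1S,6R)-2,2,6-trimethyl-7-oxabicyclo[4.1.0]heptane-1-carbaldehyde | O=C[C@@]12O[C@]1(C)CCCC2(C)C | intermediate
22 | dimethyl (1-diazo-2-oxopropyl)phosphonate | COP(=O)(OC)C(=[N+]=[N-])C(C)=O | starting material
23 | (1R,6R)-1-ethynyl-2,2,6-trimethyl-7-oxabicyclo[4.1.0]heptane | C#C[C@@]12O[C@]1(C)CCCC2(C)C | intermediate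
24 | ethyl (2E)-3-methyl-5-[(1R,6R)-2,2,6-trimethyl-7-oxabicyclo[4.1.0]heptan-1-yl]pent-2-en-4-ynoate | CCOC(=O)/C=C(C)/C#C[C@@]12O[C@]1(C)CCCC2(C)C | intermediate
25 | (2E)-5-[(2R)-2-hydroxy-2,6,6-trimethylcyclohexylidene]-3-methylpenta-2,4-dien-1-ol, allene axis R | OC/C=C(C)/C([H])=[C@@]=C1C(C)(C)CCC[C@@]1(C)O | intermediate
26 | (2E)-3-[(2S,7aR)-4,4,7a-trimethyl-2,4,5,6,7,7a-hexahydro-1-benzofuran-2-yl]but-2-en-1-ol | OC/C=C(C)/[C@@H]1C=C2C(C)(C)CCC[C@@]2(C)O1 | intermediate
27 | (2S,7aR)-2-[(2E)-4-bromobut-2-en-2-yl]-4,4,7a-trimethyl-2,4,5,6,7,7a-hexahydro-1-benzofuran | BrC/C=C(C)/[C@@H]1C=C2C(C)(C)CCC[C@@]2(C)O1 | intermediate (not isolated)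
28 | furanoid C15 triphenylphosphonium bromide | [Br-].c1ccccc1[P+](c1ccccc1)(c1ccccc1)C/C=C(C)/[C@@H]1C=C2C(C)(C)CCC[C@@]2(C)O1 | intermediate
29 | (2E,4E,6E)-2,7-dimethylocta-2,4,6-trienedial | O=C/C(C)=C/C=C/C=C(C)/C=O | starting material
30 | all-E C25 furanoid apocarotenal (5'R,8'S) | O=C/C(C)=C/C=C/C=C(C)/C=C/C=C(C)/[C@@H]1C=C2C(C)(C)CCC[C@@]2(C)O1 | intermediate
31 | (5R,6S,5'R,8'S)-5',8'-epoxy-5,6,5',8'-tetrahydro-β,β-carotene-5,6-diol | CC(/C=C/C=C(C)/C=C/[C@]1(O)C(C)(C)CCC[C@@]1(C)O)=C\C=C\C=C(C)\C=C\C=C(/C)[C@@H]1C=C2C(C)(C)CCC[C@@]2(C)O1 | target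

**Step count**

- Total step count: 22.
- Longest linear sequence: 12 steps (steps 1–7, 9–12 and 22, from geraniol).
- The ring B branch needs 10 steps (13–22).

**Steps most likely to fail**

Step 6. Several things could go wrong.
- The tertiary C1 radical may take up a second hydrogen atom before it reaches the crowded C6.
- A C7 enolate may expel the carbonate.
- The alcohol may open the activated enol carbonate.

The fallback sets out from 8. Markovnikov addition of HBr (HBr in AcOH, CH2Cl2, 0 °C) to the prenyl alkene should give the tertiary bromide F1. A tin hydride chain reaction follows (Bu3SnH by syringe pump, AIBN, benzene, 80 °C). This is the established way to cyclise alkyl halides onto beta-oxygenated acrylates. It forms the same C1–C6 bond under the same tether control in an aprotic neutral medium. There C7 is quenched as a radical and never passes through an enolate. The fallback rejoins the route at 9.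

Step 9. The beta-carbonate aldehyde may enolise on the Lewis-acidic chromium salts and lose its carbonate. The electron-poor alkenyl group may pass only sluggishly from nickel to chromium. It may also leak to the Z form, which lactonises.

The fallback sets out from 10 and changes both the nucleophile and its oxidation level.
- Hydrozirconation of tert-butyl(but-2-yn-1-yloxy)dimethylsilane with Cp2Zr(H)Cl, transmetalation with Me2Zn and addition of the mild alkenylzinc to 10 should give the silyl-protected allylic alcohol F2.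
- Burgess dehydration gives the dienyl silyl ether F3.
- Bu4NF gives the dienol carbonate F4.
- K2CO3 in MeOH removes the carbonate, and the route is rejoined at 15.

Step 19. Reversible ionisation at the doubly allylic C8' on the metal may erode the axis-to-centre transfer. The vinylallene may also be diverted into other cycloisomerisation channels.

The fallback sets out from 21 and uses the classical epoxide-to-furanoid rearrangement.
- A Horner–Wadsworth–Emmons reaction with triethyl 3-methyl-4-phosphonocrotonate (LiN(SiMe3)2, THF, −78 to 0 °C) gives the epoxy dienoate F5.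
- A trace of HCl in CHCl3 opens C6'–O and lets O5' attack C8' with retention at C5'. This gives the furanoid ester F6 together with its C8' epimer F7, which is removed by chromatography.
- i-Bu2AlH reduces F6, and the route is rejoined at 26.

**Further compounds**

F1 | step 6 | methyl (2Z)-2-[(5R)-5-(4-bromo-4-methylpentyl)-5-methyl-2-oxo-1,3-dioxolan-4-ylidene]acetate | COC(=O)/C=C1\OC(=O)O[C@]1(C)CCCC(C)(C)Br
F2 | step 9 | (3aS,7aR)-3a-[(3E)-5-(tert-butyldimethylsilyloxy)-2-hydroxy-3-methylpent-3-en-1-yl]-4,4,7a-trimethylhexahydro-1,3-benzodioxol-2-one (C8 epimers) | CC(C)(C)[Si](C)(C)OC/C=C(C)/C(O)C[C@]1(OC(=O)O2)C(C)(C)CCC[C@]12C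
F3 | step 9 | (3aS,7aR)-3a-[(1E,3E)-5-(tert-butyldimethylsilyloxy)-3-methylpenta-1,3-dien-1-yl]-4,4,7a-trimethylhexahydro-1,3-benzodioxol-2-one | CC(C)(C)[Si](C)(C)OC/C=C(C)/C=C/[C@]1(OC(=O)O2)C(C)(C)CCC[C@]12C
F4 | step 9 | (3aS,7aR)-3a-[(1E,3E)-5-hydroxy-3-methylpenta-1,3-dien-1-yl]-4,4,7a-trimethylhexahydro-1,3-benzodioxol-2-one | OC/C=C(C)/C=C/[C@]1(OC(=O)O2)C(C)(C)CCC[C@]12C
F5 | step 19 | ethyl (2E,4E)-3-methyl-5-[(1S,6R)-2,2,6-trimethyl-7-oxabicyclo[4.1.0]heptan-1-yl]penta-2,4-dienoate | CCOC(=O)/C=C(C)/C=C/[C@@]12O[C@]1(C)CCCC2(C)C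
F6 | step 19 | ethyl (2E)-3-[(2S,7aR)-4,4,7a-trimethyl-2,4,5,6,7,7a-hexahydro-1-benzofuran-2-yl]but-2-enoate | CCOC(=O)/C=C(C)/[C@@H]1C=C2C(C)(C)CCC[C@@]2(C)O1
F7 | step 19 | ethyl (2E)-3-[(2R,7aR)-4,4,7a-trimethyl-2,4,5,6,7,7a-hexahydro-1-benzofuran-2-yl]but-2-enoate | CCOC(=O)/C=C(C)/[C@H]1C=C2C(C)(C)CCC[C@@]2(C)O1
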